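## The problem

The target is the O15 ester of ent-labda-7,13E-diene-15,17-diol with 30-hydroxytriacontanoic acid. In labdane numbering it is a trans-fused decalin (ring A: C1–C5 and C10; ring B: C5–C10) whose C9 carries the chain C11–C16 and whose C7=C8 alkene carries the C17 carbinol. Three contiguous stereocentres (5R, 9S, 10R) must be set, among them the quaternary C10 with its angular methyl C20. They belong to the enantiomeric labdane series, so the abundant terpenoid chiral pool of the normal series is of no use. Only C10 is independent. C5–H falls trans to C20 when hydrogen is delivered to C5 of the closed bicycle, because the axial C20 and one C4 methyl shield the other face, and C9 relaxes to the equatorial side chain whenever C8 is a ketone. The C13=C14 alkene must be made E and carried unchanged, and three primary hydroxyls (O15, O17, the chain terminus) need an ordered unmasking. The allylic C–O bonds and both alkenes are sensitive to strong acid, and the C15 ester would not survive hydride, organolithium reagents or zerovalent palladium, so it has to go on last. The route is opened by two facts: C10 is bonded directly to C9, and ring A with C5, C6 and C20 is a β-cyclogeranyl unit. An ester of the side-chain acid on O–C6 therefore places C9 in a 1,6-relationship to C10, and a [3,3] shift can form C9–C10, leave C8 as a carboxyl group and move the ring alkene C5=C10 to an exocyclic C5=C6 that later accepts C7.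

## Retrosynthesis

**Acyl bond at O15.** Target 35 is cut at the O15–acyl bond and at two silyl ethers, giving alcohol 26 (O17 masked) and the silylated C30 acid 33 by way of diester 34. This cut comes last in the forward sense because the allylic ester tolerates none of the enolate, hydride or palladium chemistry used earlier. Giving O17 and the chain terminus the same silyl group lets one fluoride treatment finish the synthesis. The forward reaction is a carbodiimide esterification of an unhindered allylic alcohol.

**The C30 acid.** Acid 33 is cut in the middle of the chain (C15–C16 of the acid), so both halves come from lactone 27. Ring opening gives bromo acid 28, which serves once as the electrophile and once, after reduction to 29 and silylation to 30, as the source of the nucleophile. A mid-chain cut is preferred to a cut near either end because it uses one cheap C15 building block twice. The forward step is a copper-catalysed sp3–sp3 Grignard coupling on a carboxylate salt.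

**C8–C17 and the oxygen pattern.** Alcohol 26 is traced through 25 and 24 to ester 23, and C8–C17 is cut by carbonylation of enol triflate 22, which comes from decalone 20. A C8 ketone is the better precursor than any C8 alkene because it also lets C9 equilibrate and places the alkene at C7=C8 through kinetic enolisation toward the C7 methylene. The forward sequence needs regioselective enolisation and a selective exchange of silyl groups (the tert-butyldimethylsilyl ether on O15 is removed beside the tert-butyldiphenylsilyl ether on O17).

**Ring B, C6–C7 and C7–C8.** Decalone 20 is cut at C6–C7 to bromomethyl ketone 19, then at C7–C8 to acid 15 through methyl ketone 17. Closing ring B at C6–C7 is preferred to a cationic closure at C5–C10 or C8–C9, which would have to create the quaternary centre and its absolute configuration in the same event. Here C10 already exists, and the closure only has to be 6-endo onto the exocyclic methylene, with hydrogen then delivered to C5 trans to C20. Precursor 19 is monocyclic with two stereocentres, of which only C10 matters.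

**C9–C10, the strategic cut.** Acid 15 is cut at C9–C10 to the achiral ester 12. No other single disconnection removes the quaternary centre, both stereocentres and all chirality at once while leaving the whole side chain and the C8 oxidation level in place. The forward reaction must form a quaternary carbon beside a tertiary one at a tetrasubstituted ring alkene and must choose one enantiotopic face of that alkene. The concerted intramolecular path meets the first demand and a chiral boron enolate the second.

**Ester 12.** Cutting the ester C–O bond gives acid 9 and β-cyclogeraniol 11, the reduction product of aldehyde 10. Both are achiral and a standard esterification joins them.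

**The side-chain acid.** Acid 9 is traced through alcohol 7 and the doubly protected diol 6 to allylic alcohol 5. There C13–C16 and C14–C15 are cut together by methylmetalation and hydroxymethylation of alkyne 2, the 4-methoxybenzyl ether of hex-5-yn-1-ol 1. Syn carbometalation is preferred to an olefination of a methyl ketone because it gives the E-trisubstituted alkene as a single isomer.

## Roads not taken

Alternative 1: Both C5–C10 and C8–C9 are cut, so rings A and B arise together from an acyclic trienoyl imide A2. In the forward step the C9=C10 enoyl alkene, activated as the aluminium chelate of its oxazolidinone imide, adds across the C5=C6–C7=C8 diene to give cycloadduct A1.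
- Merits: two rings, two C–C bonds and four stereocentres (C5, C8, C9, C10) are set in one step under a recoverable auxiliary, in a reaction class whose facial control is well understood. In stereochemical yield per step this is better than step 8 of the chosen plan, and it does not rest on an untested substrate class.
- Weak points: the dienophile of A2 is a β,β-disubstituted enoyl imide, the least reactive kind, and it must form the quaternary C10 while the diene terminus C5 sits beside the C4 gem-dimethyl group. Trans fusion in a decatriene-type cyclisation is not assured. A1 has its alkene at C6=C7 and an sp3 C8, so the alkene still has to be moved to C7=C8 without any thermodynamic bias. C11 arrives as an acyl carbon, so C12–C16 remain to be attached by reduction and an sp3–sp3 coupling at a neopentyl-type carbon.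
- Comparison: the chosen plan sets fewer centres in its key step but delivers acid 15 with C8 oxidised, the side chain complete and the alkene handle where ring B needs it.

Alternative 2: C9–C11 is cut. An alkylcopper made from iodide A5 is bound to the deprotonated N-phenylcarbamate of the bicyclic allylic alcohol A4 and delivered to C9 on the carbamate face with allylic transposition, giving A3.
- Merits: the union is convergent, the C7=C8 alkene appears in the same step, and A3 already holds every carbon of the diol with O15 and O17 differently masked, about three steps from the target. In convergence this is better than the chosen plan, which carries the side chain linearly from step 1.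
- Weak points: A4 must be enantiopure in the ent series, so the real problem (C5, C10) is only moved into its preparation. An extra stereocentre at C7, on the C20 face, has to be installed merely to be destroyed. The new bond forms beside the quaternary C10 on the face of the axial C20 methyl, the least accessible trajectory of the bicycle. An unactivated primary alkylcopper is a reluctant partner, and direct substitution without transposition competes.
- Comparison: against the lost convergence the chosen plan sets an absolute configuration drawn from a reagent available in both antipodes and a hindered C9–C10 bond made intramolecularly.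

Alternative 3: C12–C13 is cut. The N-hydroxyphthalimide ester A7 of the bicyclic propanoic acid loses CO2 at a nickel–bipyridine cathode, and the primary C12 radical is coupled with alkenyl iodide A8, which already carries the C30 ester, to give A6.
- Merits: this is the most convergent of the four. The C12 radical is unhindered and remote from every stereocentre, esters are tolerated, and A6 is one desilylation from the target. As an endgame it is better than steps 15–22 of the chosen plan.
- Weak points: A8 holds an allylic carboxylate next to the alkenyl iodide, and low-valent nickel ionises allylic esters, so loss of the acyl chain competes. The E geometry of the trisubstituted alkenyl partner has to survive. Above all, the cut is far from the stereocentres: A7 needs the whole ent-bicycle with C7=C8 and C17 in place, so this is an endgame and not a solution for the core.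
- Comparison: it could be grafted onto a core made as in steps 6–14. The chosen plan instead avoids any late C–C coupling by fixing the E alkene first (step 2), at the price of carrying that alkene through the radical ring closure.

Key step: step 8

Assumption: the acyl residue is read as 30-hydroxytriacontanoyl (29 methylene carbons between the carbonyl carbon and the terminal oxygen), i.e. two C15 units.

Assumption: the (S,S) boron controller is written in step 8; its sense of induction on this substrate class has to be assigned on 15 itself, and the (R,R) reagent is used if the sense proves opposite.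

## Route

Step 1
Reactants: 1 hex-5-yn-1-ol
Product: 2 1-[(hex-5-yn-1-yloxy)methyl]-4-methoxybenzene
Conditions: NaH, PMBCl, Bu4NI (cat.), THF/DMF, 0 °C → rt
Reagents that add atoms: 4-methoxybenzyl chloride, COc1ccc(CCl)cc1
Why: Williamson etherification; the alkoxide forms well before the alkyne C–H is touched, and the 4-methoxybenzyl ether tolerates organoaluminium reagents and can later be removed beside a silyl ether.

Step 2
Reactants: 2 1-[(hex-5-yn-1-yloxy)methyl]-4-methoxybenzene
Product: 5 (E)-7-(4-methoxybenzyloxy)-3-methylhept-2-en-1-ol, via alkenyldimethylalane 3 (not isolated), via lithium alkenylaluminate 4 (not isolated)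
Conditions: Me3Al, Cp2ZrCl2 (25 mol %), CH2Cl2, 0 °C → rt; evaporation, hexane/THF; n-BuLi, −78 °C; (CH2O)n, −78 °C → rt; aqueous potassium sodium tartrate
Reagents that add atoms: trimethylaluminium, C[Al](C)C; formaldehyde (as paraformaldehyde), C=O
Why: Negishi zirconium-catalysed carboalumination adds methyl and aluminium syn across the terminal alkyne with methyl on the internal carbon, which fixes the E geometry of C13=C14; the derived aluminate is hydroxymethylated with retention.

Step 3
Reactants: 5 (E)-7-(4-methoxybenzyloxy)-3-methylhept-2-en-1-ol
Product: 6 tert-butyl{[(E)-7-(4-methoxybenzyloxy)-3-methylhept-2-en-1-yl]oxy}dimethylsilane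
Conditions: TBSCl, imidazole, DMF, 0 °C → rt
Reagents that add atoms: tert-butyldimethylsilyl chloride, CC(C)(C)[Si](C)(C)Cl
Why: Standard silylation of a primary allylic alcohol; the silyl ether is inert to the oxidations, the boron enolate, organolithium and radical steps that follow.

Step 4
Reactants: 6 tert-butyl{[(E)-7-(4-methoxybenzyloxy)-3-methylhept-2-en-1-yl]oxy}dimethylsilane
Product: 7 (E)-7-(tert-butyldimethylsilyloxy)-5-methylhept-5-en-1-ol
Conditions: DDQ, CH2Cl2/pH 7 phosphate buffer, 0 °C → rt
Reagents that add atoms: none
Why: Oxidative cleavage of the 4-methoxybenzyl ether by hydride abstraction and hydrolysis of the oxocarbenium ion; the allylic silyl ether and the trisubstituted alkene are not oxidised under buffered conditions.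

Step 5
Reactants: 7 (E)-7-(tert-butyldimethylsilyloxy)-5-methylhept-5-en-1-ol
Product: 9 (E)-7-(tert-butyldimethylsilyloxy)-5-methylhept-5-enoic acid, via aldehyde 8 (not isolated)
Conditions: TEMPO (cat.), PhI(OAc)2, MeCN/H2O, rt
Reagents that add atoms: water, O
Why: Oxoammonium-mediated oxidation of the primary alcohol to the aldehyde and, through its hydrate, to the acid; the conditions leave alkenes and silyl ethers alone.

Step 6
Reactants: 10 β-cyclocitral
Product: 11 (2,6,6-trimethylcyclohex-1-en-1-yl)methanol
Conditions: NaBH4, MeOH, 0 °C
Reagents that add atoms: none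
Why: Borohydride 1,2-reduction of the hindered enal gives β-cyclogeraniol; no stereocentre is formed.

Step 7
Reactants: 9 (E)-7-(tert-butyldimethylsilyloxy)-5-methylhept-5-enoic acid; 11 (2,6,6-trimethylcyclohex-1-en-1-yl)methanol
Product: 12 (2,6,6-trimethylcyclohex-1-en-1-yl)methyl (E)-7-(tert-butyldimethylsilyloxy)-5-methylhept-5-enoate
Conditions: EDC·HCl, DMAP, CH2Cl2, rt
Reagents that add atoms: none
Why: Steglich esterification; acyl transfer through the acylpyridinium ion copes with the neopentyl-like primary allylic alcohol without ionising it.

Step 8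
Reactants: 12 (2,6,6-trimethylcyclohex-1-en-1-yl)methyl (E)-7-(tert-butyldimethylsilyloxy)-5-methylhept-5-enoate
Product: 15 (2S,5E)-7-(tert-butyldimethylsilyloxy)-5-methyl-2-[(1S)-1,3,3-trimethyl-2-methylidenecyclohexyl]hept-5-enoic acid, via boron ketene acetal 13 (not isolated), via acyloxyborane 14 (not isolated)
Conditions: (4S,5S)-2-bromo-4,5-diphenyl-1,3-bis[3,5-bis(trifluoromethyl)phenylsulfonyl]-1,3,2-diazaborolidine (1.2 equiv), i-Pr2NEt, CH2Cl2, −78 °C; then −20 °C → 23 °C, prolonged; pH 7 buffer work-up
Reagents that add atoms: none
Why: Proposed new method: soft enolisation of the only enolisable ester by the B-bromodiazaborolidine and the amine should give boron ketene acetal 13, in which the enol unit C9=C8–O and the allyl unit C6–C5=C10 are joined through oxygen, so a concerted [3,3]-sigmatropic shift through a six-membered chair can break O–C6 as C9–C10 forms and give acyloxyborane 14, hydrolysed on work-up to acid 15 with the exocyclic C5=C6 methylene. The closest known reaction type is the enantioselective ester-enolate (Ireland–)Claisen rearrangement of chiral boron enolates of acyclic allyl esters with di- and trisubstituted alkenes, which already builds quaternary carbons beside tertiary ones; what has not been shown is a tetrasubstituted, ring-embedded alkene such as that of a β-cyclogeranyl ester, although thermal Claisen variants on cyclohexenylmethyl systems are established. No ring is closed in this step. C10 is set by the (S,S)-sulfonamide ligands on boron, which select one of the two mirror-image chairs and hence one face of C10; C9 follows from the enolate geometry (C11 cis to O–B lies equatorial in the chair and gives the configuration drawn), and a C9 epimer would converge in step 11. The only selectivity the step must deliver is therefore the enantiofacial one at C10. Chemoselectivity is secured because 12 has a single enolisable carbonyl group and the silyl ether offers no site for boron, and regiochemistry because the suprafacial path can bring C9 only to C10.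

Step 9
Reactants: 15 (2S,5E)-7-(tert-butyldimethylsilyloxy)-5-methyl-2-[(1S)-1,3,3-trimethyl-2-methylidenecyclohexyl]hept-5-enoic acid
Product: 17 (3S,6E)-8-(tert-butyldimethylsilyloxy)-6-methyl-3-[(1S)-1,3,3-trimethyl-2-methylidenecyclohexyl]oct-6-en-2-one, via dilithium gem-diolate 16 (not isolated)
Conditions: MeLi (3 equiv), Et2O, 0 °C → rt; inverse quench into cold aqueous NH4Cl
Reagents that add atoms: methyllithium, [Li]C
Why: Addition of methyllithium to the lithium carboxylate stops at the dilithium diolate, which collapses to the methyl ketone only on hydrolysis; the added methyl becomes C7, and any erosion at C9 is immaterial because C9 is equilibrated in step 11.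

Step 10
Reactants: 17 (3S,6E)-8-(tert-butyldimethylsilyloxy)-6-methyl-3-[(1S)-1,3,3-trimethyl-2-methylidenecyclohexyl]oct-6-en-2-one
Product: 19 (3S,6E)-1-bromo-8-(tert-butyldimethylsilyloxy)-6-methyl-3-[(1S)-1,3,3-trimethyl-2-methylidenecyclohexyl]oct-6-en-2-one, via trimethylsilyl enol ether 18 (not isolated)
Conditions: LiN(i-Pr)2, TMSCl, THF, −78 °C; then NBS, NaHCO3, −78 → 0 °C
Reagents that add atoms: N-bromosuccinimide, O=C1CCC(=O)N1Br
Why: Kinetic deprotonation takes the methyl group and not the hindered C9 methine, and the silyl enol ether is brominated at C7 far faster than either isolated alkene reacts; the sequence avoids strong acid, which the allylic silyl ether and the alkenes would not tolerate.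

Step 11
Reactants: 19 (3S,6E)-1-bromo-8-(tert-butyldimethylsilyloxy)-6-methyl-3-[(1S)-1,3,3-trimethyl-2-methylidenecyclohexyl]oct-6-en-2-one
Product: 20 (5R,9S,10R,13E)-15-(tert-butyldimethylsilyloxy)-17-norlabd-13-en-8-one (labdane numbering; trans-fused; side chain equatorial)
Conditions: Bu3SnH (syringe pump), AIBN, PhH (0.01 M), 80 °C; then NaOMe, MeOH, rt
Reagents that add atoms: none
Why: Bromine abstraction gives the electrophilic C7 α-keto radical, which should add 6-endo-trig to the unsubstituted terminus C6 of the 1,1-disubstituted alkene, the usual mode for 2-oxohex-5-enyl radicals. The tertiary C5 radical then takes hydrogen from the stannane on the face opposite the axial C20 and C4 methyl groups, which sets the trans ring fusion. NaOMe equilibrates C9 through the C8 enolate to the equatorial side chain.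

Step 12
Reactants: 20 (5R,9S,10R,13E)-15-(tert-butyldimethylsilyloxy)-17-norlabd-13-en-8-one
Product: 22 (5R,9S,10R,13E)-15-(tert-butyldimethylsilyloxy)-17-norlabda-7,13-dien-8-yl trifluoromethanesulfonate, via potassium enolate 21 (not isolated)
Conditions: KN(SiMe3)2, THF, −78 °C; PhNTf2, −78 → 0 °C
Reagents that add atoms: N-phenylbis(trifluoromethanesulfonimide), O=S(=O)(N(c1ccccc1)S(=O)(=O)C(F)(F)F)C(F)(F)F
Why: A bulky amide base under kinetic control removes a C7 methylene proton and not the hindered C9 methine, so O-sulfonylation places the alkene at C7=C8 and leaves C9 untouched.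

Step 13
Reactants: 22 (5R,9S,10R,13E)-15-(tert-butyldimethylsilyloxy)-17-norlabda-7,13-dien-8-yl trifluoromethanesulfonate
Product: 23 methyl (5R,9S,10R,13E)-15-(tert-butyldimethylsilyloxy)labda-7,13-dien-17-oate
Conditions: Pd(OAc)2 (10 mol %), PPh3, Et3N, MeOH, DMF, CO (1 atm), 60 °C
Reagents that add atoms: carbon monoxide, [C-]#[O+]; methanol, CO
Why: Palladium-catalysed methoxycarbonylation of an enol triflate (oxidative addition, CO insertion, methanolysis) installs C17; the allylic silyl ether is not a leaving group for zerovalent palladium.

Step 14
Reactants: 23 methyl (5R,9S,10R,13E)-15-(tert-butyldimethylsilyloxy)labda-7,13-dien-17-oate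
Product: 24 (5R,9S,10R,13E)-15-(tert-butyldimethylsilyloxy)labda-7,13-dien-17-ol
Conditions: i-Bu2AlH, CH2Cl2, −78 °C; aqueous potassium sodium tartrate
Reagents that add atoms: none
Why: Clean 1,2-reduction of the conjugated ester to the allylic alcohol; nothing else in the molecule is reducible.

Step 15
Reactants: 24 (5R,9S,10R,13E)-15-(tert-butyldimethylsilyloxy)labda-7,13-dien-17-ol
Product: 25 (5R,9S,10R,13E)-15-(tert-butyldimethylsilyloxy)-17-(tert-butyldiphenylsilyloxy)labda-7,13-diene
Conditions: TBDPSCl, imidazole, DMF, rt
Reagents that add atoms: tert-butyl(chloro)diphenylsilane, CC(C)(C)[Si](Cl)(c1ccccc1)c1ccccc1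
Why: Silylation of the primary allylic C17 alcohol with the more acid-stable silyl group sets up the differentiation of O15 and O17.

Step 16
Reactants: 25 (5R,9S,10R,13E)-15-(tert-butyldimethylsilyloxy)-17-(tert-butyldiphenylsilyloxy)labda-7,13-diene
Product: 26 (5R,9S,10R,13E)-17-(tert-butyldiphenylsilyloxy)labda-7,13-dien-15-ol
Conditions: PPTS, MeOH, rt
Reagents that add atoms: none
Why: Mild acid-catalysed methanolysis cleaves the primary tert-butyldimethylsilyl ether much faster than the tert-butyldiphenylsilyl ether, and the acid is too weak to ionise the allylic positions.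

Step 17
Reactants: 27 ω-pentadecalactone
Product: 28 15-bromopentadecanoic acid
Conditions: HBr (33% in AcOH), H2SO4 (cat.), 90 °C
Reagents that add atoms: hydrogen bromide, Br
Why: Acid-promoted alkyl–oxygen cleavage of the macrolactone by bromide opens the ring to the ω-bromo acid.

Step 18
Reactants: 28 15-bromopentadecanoic acid
Product: 29 15-bromopentadecan-1-ol
Conditions: BH3·THF, THF, 0 °C → rt; MeOH
Reagents that add atoms: none
Why: Borane reduces the carboxylic acid chemoselectively through the acyloxyborane and leaves the primary bromide untouched.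

Step 19
Reactants: 29 15-bromopentadecan-1-ol
Product: 30 [(15-bromopentadecyl)oxy](tert-butyl)diphenylsilane
Conditions: TBDPSCl, imidazole, CH2Cl2/DMF, rt
Reagents that add atoms: tert-butyl(chloro)diphenylsilane, CC(C)(C)[Si](Cl)(c1ccccc1)c1ccccc1
Why: Standard silylation; the silyl ether survives Grignard formation and matches the O17 protecting group for a common final deprotection.

Step 20
Reactants: 30 [(15-bromopentadecyl)oxy](tert-butyl)diphenylsilane; 28 15-bromopentadecanoic acid
Product: 33 30-(tert-butyldiphenylsilyloxy)triacontanoic acid, via Grignard reagent 31 (not isolated), via chloromagnesium carboxylate 32 (not isolated)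
Conditions: 30, Mg, THF, 50 °C; separately 28, MeMgCl (1 equiv), THF, −20 °C; combine, Li2CuCl4 (5 mol %), −20 °C → rt; aqueous citric acid
Reagents that add atoms: none
Why: Copper-catalysed cross-coupling of a primary alkyl Grignard reagent with a primary alkyl bromide; the carboxylate, protected as its magnesium salt, is inert to the organocopper intermediate.

Step 21
Reactants: 26 (5R,9S,10R,13E)-17-(tert-butyldiphenylsilyloxy)labda-7,13-dien-15-ol; 33 30-(tert-butyldiphenylsilyloxy)triacontanoic acid
Product: 34 (5R,9S,10R,13E)-17-(tert-butyldiphenylsilyloxy)labda-7,13-dien-15-yl 30-(tert-butyldiphenylsilyloxy)triacontanoate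
Conditions: EDC·HCl, DMAP, CH2Cl2, rt
Reagents that add atoms: none
Why: Steglich esterification of the unhindered primary allylic alcohol under neutral conditions that do not ionise the allylic C–O bond.

Step 22
Reactants: 34 (5R,9S,10R,13E)-17-(tert-butyldiphenylsilyloxy)labda-7,13-dien-15-yl 30-(tert-butyldiphenylsilyloxy)triacontanoate
Product: 35 (5R,9S,10R,13E)-17-hydroxylabda-7,13-dien-15-yl 30-hydroxytriacontanoate
Conditions: HF·pyridine, pyridine/THF, 0 °C → rt
Reagents that add atoms: none
Why: Fluoride cleaves both silyl ethers; the buffered reagent leaves the allylic ester and both alkenes intact, and the two hydroxyls are too far from the ester for acyl migration.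

## Compound list

1 | hex-5-yn-1-ol | C#CCCCCO | starting material
2 | 1-[(hex-5-yn-1-yloxy)methyl]-4-methoxybenzene | C#CCCCCOCc1ccc(OC)cc1 | intermediate
3 | [(E)-6-(4-methoxybenzyloxy)-2-methylhex-1-en-1-yl]dimethylalane | C/C(=C\[Al](C)C)CCCCOCc1ccc(OC)cc1 | intermediate
4 | lithium butyl[(E)-6-(4-methoxybenzyloxy)-2-methylhex-1-en-1-yl]dimethylaluminate | [Li+].CCCC[Al-](C)(C)/C=C(\C)CCCCOCc1ccc(OC)cc1 | intermediate
5 | (E)-7-(4-methoxybenzyloxy)-3-methylhept-2-en-1-ol | C/C(=C\CO)CCCCOCc1ccc(OC)cc1 | intermediate
6 | tert-butyl{[(E)-7-(4-methoxybenzyloxy)-3-methylhept-2-en-1-yl]oxy}dimethylsilane | C/C(=C\CO[Si](C)(C)C(C)(C)C)CCCCOCc1ccc(OC)cc1 | intermediate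
7 | (E)-7-(tert-butyldimethylsilyloxy)-5-methylhept-5-en-1-ol | C/C(=C\CO[Si](C)(C)C(C)(C)C)CCCCO | intermediate
8 | (E)-7-(tert-butyldimethylsilyloxy)-5-methylhept-5-enal | C/C(=C\CO[Si](C)(C)C(C)(C)C)CCCC=O | intermediate
9 | (E)-7-(tert-butyldimethylsilyloxy)-5-methylhept-5-enoic acid | C/C(=C\CO[Si](C)(C)C(C)(C)C)CCCC(=O)O | intermediate
10 | β-cyclocitral (2,6,6-trimethylcyclohex-1-ene-1-carbaldehyde) | CC1=C(C=O)C(C)(C)CCC1 | starting material
11 | (2,6,6-trimethylcyclohex-1-en-1-yl)methanol (β-cyclogeraniol) | CC1=C(CO)C(C)(C)CCC1 | intermediate
12 | (2,6,6-trimethylcyclohex-1-en-1-yl)methyl (E)-7-(tert-butyldimethylsilyloxy)-5-methylhept-5-enoate | C/C(=C\CO[Si](C)(C)C(C)(C)C)CCCC(=O)OCC1=C(C)CCCC1(C)C | intermediate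
13 | boron ketene acetal of 12, O-bound to the (4S,5S)-4,5-diphenyl-1,3-bis[3,5-bis(trifluoromethyl)phenylsulfonyl]-1,3,2-diazaborolidin-2-yl group, C11 cis to O–B | C/C(=C\CO[Si](C)(C)C(C)(C)C)CC/C=C(/OCC1=C(C)CCCC1(C)C)OB2N(S(=O)(=O)c3cc(cc(c3)C(F)(F)F)C(F)(F)F)[C@@H](c3ccccc3)[C@H](c3ccccc3)N2S(=O)(=O)c3cc(cc(c3)C(F)(F)F)C(F)(F)F | intermediate
14 | acyloxyborane of acid 15 with the same (4S,5S)-diazaborolidin-2-yl group | C/C(=C\CO[Si](C)(C)C(C)(C)C)CC[C@H](C(=O)OB2N(S(=O)(=O)c3cc(cc(c3)C(F)(F)F)C(F)(F)F)[C@@H](c3ccccc3)[C@H](c3ccccc3)N2S(=O)(=O)c3cc(cc(c3)C(F)(F)F)C(F)(F)F)[C@]1(C)CCCC(C)(C)C1=C | intermediate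
15 | (2S,5E)-7-(tert-butyldimethylsilyloxy)-5-methyl-2-[(1S)-1,3,3-trimethyl-2-methylidenecyclohexyl]hept-5-enoic acid | C/C(=C\CO[Si](C)(C)C(C)(C)C)CC[C@H](C(=O)O)[C@]1(C)CCCC(C)(C)C1=C | intermediate
16 | dilithium (3S,6E)-8-(tert-butyldimethylsilyloxy)-6-methyl-3-[(1S)-1,3,3-trimethyl-2-methylidenecyclohexyl]oct-6-ene-2,2-diolate | [Li+].[Li+].C/C(=C\CO[Si](C)(C)C(C)(C)C)CC[C@H](C(C)([O-])[O-])[C@]1(C)CCCC(C)(C)C1=C | intermediate
17 | (3S,6E)-8-(tert-butyldimethylsilyloxy)-6-methyl-3-[(1S)-1,3,3-trimethyl-2-methylidenecyclohexyl]oct-6-en-2-one | C/C(=C\CO[Si](C)(C)C(C)(C)C)CC[C@H](C(C)=O)[C@]1(C)CCCC(C)(C)C1=C | intermediate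
18 | trimethylsilyl enol ether of 17 at C7=C8 (2-trimethylsilyloxy-1-ene) | C/C(=C\CO[Si](C)(C)C(C)(C)C)CC[C@H](C(=C)O[Si](C)(C)C)[C@]1(C)CCCC(C)(C)C1=C | intermediate
19 | (3S,6E)-1-bromo-8-(tert-butyldimethylsilyloxy)-6-methyl-3-[(1S)-1,3,3-trimethyl-2-methylidenecyclohexyl]oct-6-en-2-one | C/C(=C\CO[Si](C)(C)C(C)(C)C)CC[C@H](C(=O)CBr)[C@]1(C)CCCC(C)(C)C1=C | intermediate
20 | (5R,9S,10R,13E)-15-(tert-butyldimethylsilyloxy)-17-norlabd-13-en-8-one | C/C(=C\CO[Si](C)(C)C(C)(C)C)CC[C@@H]1C(=O)CC[C@@H]2C(C)(C)CCC[C@@]12C | intermediate
21 | potassium C7=C8 enolate of 20 | [K+].C/C(=C\CO[Si](C)(C)C(C)(C)C)CC[C@@H]1C([O-])=CC[C@@H]2C(C)(C)CCC[C@@]12C | intermediate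
22 | (5R,9S,10R,13E)-15-(tert-butyldimethylsilyloxy)-17-norlabda-7,13-dien-8-yl trifluoromethanesulfonate | C/C(=C\CO[Si](C)(C)C(C)(C)C)CC[C@@H]1C(OS(=O)(=O)C(F)(F)F)=CC[C@@H]2C(C)(C)CCC[C@@]12C | intermediate
23 | methyl (5R,9S,10R,13E)-15-(tert-butyldimethylsilyloxy)labda-7,13-dien-17-oate | C/C(=C\CO[Si](C)(C)C(C)(C)C)CC[C@@H]1C(C(=O)OC)=CC[C@@H]2C(C)(C)CCC[C@@]12C | intermediate
24 | (5R,9S,10R,13E)-15-(tert-butyldimethylsilyloxy)labda-7,13-dien-17-ol | C/C(=C\CO[Si](C)(C)C(C)(C)C)CC[C@@H]1C(CO)=CC[C@@H]2C(C)(C)CCC[C@@]12C | intermediate
25 | (5R,9S,10R,13E)-15-(tert-butyldimethylsilyloxy)-17-(tert-butyldiphenylsilyloxy)labda-7,13-diene | C/C(=C\CO[Si](C)(C)C(C)(C)C)CC[C@@H]1C(CO[Si](c3ccccc3)(c3ccccc3)C(C)(C)C)=CC[C@@H]2C(C)(C)CCC[C@@]12C | intermediate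
26 | (5R,9S,10R,13E)-17-(tert-butyldiphenylsilyloxy)labda-7,13-dien-15-ol | C/C(=C\CO)CC[C@@H]1C(CO[Si](c3ccccc3)(c3ccccc3)C(C)(C)C)=CC[C@@H]2C(C)(C)CCC[C@@]12C | intermediate
27 | ω-pentadecalactone (oxacyclohexadecan-2-one) | O=C1CCCCCCCCCCCCCCO1 | starting material
28 | 15-bromopentadecanoic acid | OC(=O)CCCCCCCCCCCCCCBr | intermediate
29 | 15-bromopentadecan-1-ol | OCCCCCCCCCCCCCCCBr | intermediate
30 | [(15-bromopentadecyl)oxy](tert-butyl)diphenylsilane | BrCCCCCCCCCCCCCCCO[Si](c1ccccc1)(c1ccccc1)C(C)(C)C | intermediate
31 | [15-(tert-butyldiphenylsilyloxy)pentadecyl]magnesium bromide | Br[Mg]CCCCCCCCCCCCCCCO[Si](c1ccccc1)(c1ccccc1)C(C)(C)C | intermediate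
32 | chloromagnesium 15-bromopentadecanoate | Cl[Mg]OC(=O)CCCCCCCCCCCCCCBr | intermediate
33 | 30-(tert-butyldiphenylsilyloxy)triacontanoic acid | OC(=O)CCCCCCCCCCCCCCCCCCCCCCCCCCCCCO[Si](c1ccccc1)(c1ccccc1)C(C)(C)C | intermediate
34 | (5R,9S,10R,13E)-17-(tert-butyldiphenylsilyloxy)labda-7,13-dien-15-yl 30-(tert-butyldiphenylsilyloxy)triacontanoate | C/C(=C\COC(=O)CCCCCCCCCCCCCCCCCCCCCCCCCCCCCO[Si](c4ccccc4)(c4ccccc4)C(C)(C)C)CC[C@@H]1C(CO[Si](c3ccccc3)(c3ccccc3)C(C)(C)C)=CC[C@@H]2C(C)(C)CCC[C@@]12C | intermediate
35 | (5R,9S,10R,13E)-17-hydroxylabda-7,13-dien-15-yl 30-hydroxytriacontanoate (ent-labdane series) | C/C(=C\COC(=O)CCCCCCCCCCCCCCCCCCCCCCCCCCCCCO)CC[C@@H]1C(CO)=CC[C@@H]2C(C)(C)CCC[C@@]12C | target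

## Step count and least certain steps

Total step count: 22. Longest linear sequence: 17 steps (steps 1–5, 7–16, 21 and 22). Step 6 and steps 17–20 are side branches.

**Step 8 (key step, proposed new method).** The most likely failure is a rearrangement that is too slow at the tetrasubstituted ring alkene. The boron enolate would then be consumed by loss of the cyclogeranyl alkoxide (ketene formation) or by Lewis-acid ionisation of the allylic C–O bond before the shift occurs. Discrimination between the two faces of C10 may also be weak, because the alkene offers the controller two similar substituents. The fallback uses known chemistry and sets out from 12. Enolisation with LiN(i-Pr)2 and TMSCl in THF/DMPU gives the trimethylsilyl ketene acetal F1. Warming brings about the Ireland–Claisen rearrangement, and hydrolysis gives the racemic acid F2. Crystallisation with 1-phenylethylamine (whichever antipode gives the less soluble salt of the wanted enantiomer) gives the salt F3, and acidification returns to the route at 15.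

**Step 11.** Three processes threaten the ring closure:
- premature hydrogen transfer to the C7 radical before cyclisation (this only regenerates 17, which can be recycled through step 10);
- addition of the C7 radical to the C13=C14 alkene in a 7-endo or 6-exo mode;
- hydrogen delivery to C5 on the face of C20, less likely because of the two axial methyl groups.

The fallback replaces the tin hydride chain by degenerate xanthate transfer and sets out from 19. Displacement with KSC(S)OEt in acetone gives the S-(2-oxoalkyl) O-ethyl dithiocarbonate F4. Dilauroyl peroxide added in portions in refluxing 2-propanol generates the same C7 radical reversibly and without a fast hydrogen donor, so the 6-endo closure has time to occur, and the solvent reduces the C5 radical. NaOMe equilibration then returns to the route at 20.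

**Step 9.** The risks are over-addition to the tertiary alcohol if ketone is released while methyllithium is still present, and incomplete addition to the hindered carboxylate. The fallback is the diazoketone path and sets out from 15. Oxalyl chloride with catalytic DMF gives the acid chloride F5. Diazomethane gives the diazoketone F6, and brief treatment with 48% HBr in ether at −10 °C gives 19 directly, so the route is rejoined at 19 and step 10 is bypassed. The contact time must be short because of the allylic silyl ether.

**Step 2.** The alkenylalane may be captured incompletely by formaldehyde, so that protonation to the simple alkene competes; some loss of regioselectivity in the carbometalation is also possible. The fallback sets out from 2. The alane 3 is formed as before and trapped with ethyl chloroformate to give the ethyl (E)-enoate F7, which is purified and reduced with i-Bu2AlH, returning to the route at 5.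

**Step 13.** Oxidative addition and CO insertion may be slow at the hindered triflate, with reduction of the triflate to the alkene as the competing process. The fallback sets out from 22 and uses a Stille coupling with Bu3SnCH2OH (Pd(PPh3)4, LiCl, dioxane, 100 °C). This installs the hydroxymethyl group directly and returns to the route at 24, bypassing 23; no new compound arises.

## Further compounds

F1 | step 8 | trimethylsilyl ketene acetal of 12 (C11 cis to O–Si) | C/C(=C\CO[Si](C)(C)C(C)(C)C)CC/C=C(/OCC1=C(C)CCCC1(C)C)O[Si](C)(C)C
F2 | step 8 | racemic 7-(tert-butyldimethylsilyloxy)-5-methyl-2-(1,3,3-trimethyl-2-methylidenecyclohexyl)hept-5-enoic acid (15 and its enantiomer, 1:1) | C/C(=C\CO[Si](C)(C)C(C)(C)C)CC[C@H](C(=O)O)[C@]1(C)CCCC(C)(C)C1=C.C/C(=C\CO[Si](C)(C)C(C)(C)C)CC[C@@H](C(=O)O)[C@@]1(C)CCCC(C)(C)C1=C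
F3 | step 8 | 1-phenylethylammonium salt of acid 15 (amine stereochemistry not shown) | C/C(=C\CO[Si](C)(C)C(C)(C)C)CC[C@H](C(=O)[O-])[C@]1(C)CCCC(C)(C)C1=C.CC([NH3+])c1ccccc1
F4 | step 11 | O-ethyl S-{(3S,6E)-8-(tert-butyldimethylsilyloxy)-6-methyl-2-oxo-3-[(1S)-1,3,3-trimethyl-2-methylidenecyclohexyl]oct-6-en-1-yl} dithiocarbonate | C/C(=C\CO[Si](C)(C)C(C)(C)C)CC[C@H](C(=O)CSC(=S)OCC)[C@]1(C)CCCC(C)(C)C1=C
F5 | step 9 | acid chloride of 15 | C/C(=C\CO[Si](C)(C)C(C)(C)C)CC[C@H](C(=O)Cl)[C@]1(C)CCCC(C)(C)C1=C
F6 | step 9 | diazomethyl ketone from 15 | C/C(=C\CO[Si](C)(C)C(C)(C)C)CC[C@H](C(=O)C=[N+]=[N-])[C@]1(C)CCCC(C)(C)C1=C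
F7 | step 2 | ethyl (E)-7-(4-methoxybenzyloxy)-3-methylhept-2-enoate | CCOC(=O)/C=C(\C)CCCCOCc1ccc(OC)cc1
F0 | step 13 | none | none
A1 | alternative 1 | trans-fused cycloadduct with the imide carbonyl (C11) on C9, a C6=C7 alkene and silylated C17 on C8 | O=C(N1C(=O)OC[C@H]1Cc1ccccc1)[C@@H]1[C@H](CO[Si](C)(C)C(C)(C)C)C=C[C@@H]2C(C)(C)CCC[C@@]12C
A2 | alternative 1 | (R)-4-benzyl-3-[(2E,8E,10E)-12-(tert-butyldimethylsilyloxy)-3,7,7-trimethyldodeca-2,8,10-trienoyl]oxazolidin-2-one | O=C(/C=C(\C)CCCC(C)(C)/C=C/C=C/CO[Si](C)(C)C(C)(C)C)N1C(=O)OC[C@H]1Cc1ccccc1
A3 | alternative 2 | ent-labda-7,13E-diene-15,17-diol 15-(4-methoxybenzyl) ether 17-(tert-butyldimethylsilyl) ether | C/C(=C\COCc1ccc(OC)cc1)CC[C@@H]1C(CO[Si](C)(C)C(C)(C)C)=CC[C@@H]2C(C)(C)CCC[C@@]12C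
A4 | alternative 2 | N-phenylcarbamate of the ent-series bicyclic allylic alcohol (C8=C9 alkene, silylated C17 on C8, carbamate on C7 on the face of C20) | C1=C(CO[Si](C)(C)C(C)(C)C)[C@H](OC(=O)Nc3ccccc3)C[C@@H]2C(C)(C)CCC[C@@]12C
A5 | alternative 2 | 1-({[(E)-5-iodo-3-methylpent-2-en-1-yl]oxy}methyl)-4-methoxybenzene | C/C(=C\COCc1ccc(OC)cc1)CCI
A6 | alternative 3 | bis(tert-butyldimethylsilyl) ether of the target | C/C(=C\COC(=O)CCCCCCCCCCCCCCCCCCCCCCCCCCCCCO[Si](C)(C)C(C)(C)C)CC[C@@H]1C(CO[Si](C)(C)C(C)(C)C)=CC[C@@H]2C(C)(C)CCC[C@@]12C
A7 | alternative 3 | N-hydroxyphthalimide ester of the bicyclic propanoic acid (C9–C11–C12–CO2N, silylated C17) | O=C(CC[C@@H]1C(CO[Si](C)(C)C(C)(C)C)=CC[C@@H]2C(C)(C)CCC[C@@]12C)ON3C(=O)c4ccccc4C3=O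
A8 | alternative 3 | (E)-3-iodobut-2-en-1-yl 30-(tert-butyldimethylsilyloxy)triacontanoate | C/C(I)=C\COC(=O)CCCCCCCCCCCCCCCCCCCCCCCCCCCCCO[Si](C)(C)C(C)(C)C
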